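**Strategy.** The trihydroxy ring (C1–C6) is disconnected at C2–C3. Its C3 carbinol and C6 carbinol are 1,4-related through C2 and C1, the retron of a reductive aldehyde–enone coupling. The ring precursor is therefore an acyclic β-hydroxy aldehyde bearing an isopropenyl ketone, made from (R)-lactic acid. SmI2 joins the two electrophilic carbons C3 and C2, closes the ring, sets C3 cis to the C5 hydroxyl by chelation and leaves C1 as an enolate position for the second methyl group. Axial addition of a six-carbon enynol to the C6 ketone, alkyne reduction and two Wittig reactions with a ten-carbon dialdehyde and an acetylenic fifteen-carbon phosphonium salt complete the carotenoid.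

Key step: step 6

Remark: carotenoid numbering is used (C1–C6 for the trihydroxy ring, primed locants for the acetylenic half). The SMILES is read as the (3S,5S,6S,3'R) isomer, in which the 3- and 5-hydroxyls are cis and the 6-hydroxyl is trans to both.

**Route**

Step 1
Reactants: 1 (R)-lactic acid; 2 pivalaldehyde
Product: 3 (2R,5R)-2-tert-butyl-5-methyl-1,3-dioxolan-4-one (cis isomer)
Conditions: cat. TsOH, cat. H2SO4, pentane, reflux with azeotropic removal of water; crystallization from pentane, −78 °C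
Reagents that add atoms: none
Why: Acid-catalysed acetalization under thermodynamic control should give mainly the cis-dioxolanone (freed from the trans isomer by crystallization), in which the lactate stereocentre fixes the configuration of the new acetal carbon.

Step 2
Reactants: 3 (2R,5R)-2-tert-butyl-5-methyl-1,3-dioxolan-4-one; 4 allyl bromide
Product: 5 (2R,5S)-2-tert-butyl-5-methyl-5-(prop-2-en-1-yl)-1,3-dioxolan-4-one
Conditions: LiN(i-Pr)2, THF, −78 °C; then 4, −78 → −20 °C
Reagents that add atoms: none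
Why: Enolate alkylation with self-regeneration of the stereocentre: the planar lithium enolate is attacked by allyl bromide anti to the tert-butyl group, so the quaternary carbon that becomes C5 carries the allyl group in the place of the former hydrogen.

Step 3
Reactants: 5 (2R,5S)-2-tert-butyl-5-methyl-5-(prop-2-en-1-yl)-1,3-dioxolan-4-one; 6 N,O-dimethylhydroxylamine hydrochloride
Product: 7 (2S)-2-hydroxy-N-methoxy-N,2-dimethylpent-4-enamide
Conditions: i-PrMgCl (3 equiv), THF, −20 → 0 °C; aq NH4Cl
Reagents that add atoms: none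
Why: Aminolysis of the activated acylal lactone by the chloromagnesium amide of N,O-dimethylhydroxylamine (Weinreb amide formation) opens the ring, and the hemiacetal left on the tertiary oxygen loses pivalaldehyde on work-up without touching the quaternary stereocentre.

Step 4
Reactants: 7 (2S)-2-hydroxy-N-methoxy-N,2-dimethylpent-4-enamide; 8 isopropenylmagnesium bromide
Product: 9 (4S)-4-hydroxy-2,4-dimethylhepta-1,6-dien-3-one
Conditions: 8 (3.5 equiv), THF, 0 °C; aq NH4Cl
Reagents that add atoms: none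
Why: Weinreb ketone synthesis: one equivalent of the Grignard reagent deprotonates the hydroxyl, the next adds to give a chelated tetrahedral intermediate that releases the enone only on quench, so neither double nor conjugate addition can follow.

Step 5
Reactants: 9 (4S)-4-hydroxy-2,4-dimethylhepta-1,6-dien-3-one
Product: 11 (3S)-3-hydroxy-3,5-dimethyl-4-oxohex-5-enal, via triol enone 10 (not isolated)
Conditions: OsO4 (cat.), NaIO4 (4 equiv), 2,6-lutidine, dioxane/H2O, rt
Reagents that add atoms: osmium tetroxide, O=[Os](=O)(=O)=O; sodium periodate, [Na+].[O-]I(=O)(=O)=O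
Why: Lemieux–Johnson oxidation: electrophilic OsO4 should dihydroxylate the isolated monosubstituted alkene much faster than the electron-poor conjugated isopropenyl ketone, and periodate cleaves the diol to the aldehyde under lutidine-buffered conditions that should spare the β-hydroxy aldehyde.

Step 6
Reactants: 11 (3S)-3-hydroxy-3,5-dimethyl-4-oxohex-5-enal
Product: 12 (2S,4S)-2,4-dihydroxy-2,6-dimethylcyclohexan-1-one as a mixture of C6 epimers (ring C1, C2, C4 and C6 are carotenoid C6, C5, C3 and C1)
Conditions: SmI2 (2.2 equiv), THF (0.01 M), −78 → −20 °C; aq NH4Cl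
Reagents that add atoms: none
Why: Single-electron reduction of the aldehyde by SmI2 gives a C3 samarium ketyl (polarity reversal of the aldehyde carbon) that adds to C2, the β-carbon of the isopropenyl ketone, and a second electron converts the resulting α-keto radical into the C1–C6 samarium enolate, which is protonated only on quench. This is a ketyl–olefin reductive cyclization of the aldehyde–enone type, a known reaction of SmI2. The six-membered ring closes in the 6-endo-trig mode, because attack at C2 is the Michael-type mode whereas 5-exo attack at the methyl-bearing C1 is electronically and sterically disfavoured. The new C3 stereocentre is controlled by the C5 stereocentre: trivalent samarium bridges the ketyl oxygen and the free C5 hydroxyl, so both oxygens sit pseudo-axial on one face of a chair-like transition state with the C5 methyl pseudo-equatorial, which should give the 3,5-cis diol (3S in carotenoid numbering). The step needs cyclization to outrun α-deoxygenation of the hydroxy ketone, simple reduction and pinacol dimerization, which is secured by high dilution, the absence of HMPA and of a proton source, and the masking of the product ketone as its enolate until quench. The C1 methine forms as a mixture, which is irrelevant because C1 becomes the gem-dimethyl carbon in step 8.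

Step 7
Reactants: 12 (2S,4S)-2,4-dihydroxy-2,6-dimethylcyclohexan-1-one
Product: 13 (2S,4S)-2,6-dimethyl-2,4-bis(triethylsilyloxy)cyclohexan-1-one (C6 epimers)
Conditions: TESOTf (2.5 equiv), 2,6-lutidine, CH2Cl2, −78 → 0 °C
Reagents that add atoms: triethylsilyl trifluoromethanesulfonate, CC[Si](CC)(CC)OS(=O)(=O)C(F)(F)F
Why: Silylation with a silyl triflate and a hindered pyridine base protects the secondary and the tertiary hydroxyl in one operation, so that step 8 methylates carbon only and both oxygens prefer equatorial positions in step 9.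

Step 8
Reactants: 13 (2S,4S)-2,6-dimethyl-2,4-bis(triethylsilyloxy)cyclohexan-1-one
Product: 14 (4S,6S)-2,2,6-trimethyl-4,6-bis(triethylsilyloxy)cyclohexan-1-one
Conditions: LiN(i-Pr)2, THF, −78 → −30 °C; MeI, DMPU, −78 → 0 °C
Reagents that add atoms: iodomethane, CI
Why: Enolate alkylation: the ketone can enolize only toward carotenoid C1 because C5 is quaternary, and C-methylation of this enolate erases the C1 stereocentre and installs the gem-dimethyl group.

Step 9
Reactants: 14 (4S,6S)-2,2,6-trimethyl-4,6-bis(triethylsilyloxy)cyclohexan-1-one; 15 (2E)-3-methylpent-2-en-4-yn-1-ol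
Product: 16 (1R,2S,4S)-1-[(3E)-5-hydroxy-3-methylpent-3-en-1-yn-1-yl]-2,6,6-trimethyl-2,4-bis(triethylsilyloxy)cyclohexan-1-ol
Conditions: 15 (3 equiv), n-BuLi (6 equiv), THF, −78 → 0 °C; then 14, −78 °C → rt; aq NH4Cl
Reagents that add atoms: none
Why: 1,2-Addition of a lithium acetylide to a non-enolizable ketone: in the chair with both silyloxy groups equatorial the axial methyls on C1 and C5 block the face of the C5 methyl, so the slim acetylide should enter axially from the opposite face, placing the chain cis to the C3 and C5 oxygens and the new C6 hydroxyl trans to them (the descriptor is R here only because the alkyne outranks C1).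

Step 10
Reactants: 16 (1R,2S,4S)-1-[(3E)-5-hydroxy-3-methylpent-3-en-1-yn-1-yl]-2,6,6-trimethyl-2,4-bis(triethylsilyloxy)cyclohexan-1-ol
Product: 17 (1S,2S,4S)-1-[(1E,3E)-5-hydroxy-3-methylpenta-1,3-dien-1-yl]-2,6,6-trimethyl-2,4-bis(triethylsilyloxy)cyclohexan-1-ol
Conditions: NaAlH2(OCH2CH2OMe)2 (4 equiv), THF, 0 °C → rt; aq potassium sodium tartrate
Reagents that add atoms: none
Why: Hydroxyl-directed trans-hydroalumination of the propargylic alcohol followed by protonolysis should give the (7E)-alkene, while the trisubstituted alkene and the silyl ethers are not reduced.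

Step 11
Reactants: 17 (1S,2S,4S)-1-[(1E,3E)-5-hydroxy-3-methylpenta-1,3-dien-1-yl]-2,6,6-trimethyl-2,4-bis(triethylsilyloxy)cyclohexan-1-ol
Product: 19 {(2E,4E)-5-[(1S,2S,4S)-1-hydroxy-2,6,6-trimethyl-2,4-bis(triethylsilyloxy)cyclohexyl]-3-methylpenta-2,4-dien-1-yl}triphenylphosphonium bromide, via allylic bromide 18 (not isolated)
Conditions: CBr4 (1.2 equiv), PPh3 (2.5 equiv), 2,6-lutidine, CH2Cl2, 0 °C → rt
Reagents that add atoms: carbon tetrabromide, BrC(Br)(Br)Br; triphenylphosphine, c1ccc(cc1)P(c1ccccc1)c1ccccc1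
Why: Appel bromination should occur only at the unhindered primary allylic alcohol (the tertiary C6 hydroxyl is flanked by two quaternary carbons), and excess triphenylphosphine displaces the bromide by SN2 substitution in the same flask under non-acidic conditions that keep the silyl ethers and the tertiary dienyl carbinol intact.

Step 12
Reactants: 20 (4R,6R)-4-hydroxy-2,2,6-trimethylcyclohexan-1-one
Product: 21 (4R,6R)-4-(tert-butyldimethylsilyloxy)-2,2,6-trimethylcyclohexan-1-one
Conditions: TBSCl, imidazole, DMF, rt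
Reagents that add atoms: tert-butyldimethylsilyl chloride, CC(C)(C)[Si](C)(C)Cl
Why: Standard silylation of the secondary alcohol, needed because the next step uses a strong base and a triflating agent.

Step 13
Reactants: 21 (4R,6R)-4-(tert-butyldimethylsilyloxy)-2,2,6-trimethylcyclohexan-1-one
Product: 22 (4R)-4-(tert-butyldimethylsilyloxy)-2,6,6-trimethylcyclohex-1-en-1-yl trifluoromethanesulfonate
Conditions: LiN(i-Pr)2, THF, −78 °C; PhNTf2, −78 → 0 °C
Reagents that add atoms: N-phenylbis(trifluoromethanesulfonimide), FC(F)(F)S(=O)(=O)N(c1ccccc1)S(=O)(=O)C(F)(F)F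
Why: Enol triflate formation: the ketone has a single enolizable position (C6, since C2 is quaternary), so O-triflation of its enolate gives one regioisomer, and the C6 stereocentre is removed by design.

Step 14
Reactants: 22 (4R)-4-(tert-butyldimethylsilyloxy)-2,6,6-trimethylcyclohex-1-en-1-yl trifluoromethanesulfonate; 15 (2E)-3-methylpent-2-en-4-yn-1-ol
Product: 23 (2E)-5-[(4R)-4-(tert-butyldimethylsilyloxy)-2,6,6-trimethylcyclohex-1-en-1-yl]-3-methylpent-2-en-4-yn-1-ol
Conditions: Pd(PPh3)4 (cat.), CuI (cat.), i-Pr2NH, DMF, rt → 50 °C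
Reagents that add atoms: none
Why: Sonogashira coupling of the alkenyl triflate with the terminal alkyne (zerovalent palladium and CuI catalysis) forms the C6'–C7' bond directly at the alkyne oxidation level, tolerating the free allylic alcohol and leaving the E alkene of 15 untouched.

Step 15
Reactants: 23 (2E)-5-[(4R)-4-(tert-butyldimethylsilyloxy)-2,6,6-trimethylcyclohex-1-en-1-yl]-3-methylpent-2-en-4-yn-1-ol
Product: 25 {(2E)-5-[(4R)-4-(tert-butyldimethylsilyloxy)-2,6,6-trimethylcyclohex-1-en-1-yl]-3-methylpent-2-en-4-yn-1-yl}triphenylphosphonium bromide, via allylic bromide 24 (not isolated)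
Conditions: CBr4 (1.2 equiv), PPh3 (2.5 equiv), CH2Cl2, 0 °C → rt
Reagents that add atoms: carbon tetrabromide, BrC(Br)(Br)Br; triphenylphosphine, c1ccc(cc1)P(c1ccccc1)c1ccccc1
Why: Appel bromination of the primary allylic alcohol and SN2 displacement of the bromide by excess triphenylphosphine in one flask, under neutral conditions that preserve the silyl ether and the enyne.

Step 16
Reactants: 25 acetylenic fifteen-carbon phosphonium bromide (as in step 15); 26 (2E,4E,6E)-2,7-dimethylocta-2,4,6-trienedial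
Product: 27 (2E,4E,6E,8E,10E)-13-[(4R)-4-(tert-butyldimethylsilyloxy)-2,6,6-trimethylcyclohex-1-en-1-yl]-2,7,11-trimethyltrideca-2,4,6,8,10-pentaen-12-ynal
Conditions: NaN(SiMe3)2, THF, −78 °C; inverse addition to 26 (3 equiv), −78 → 0 °C; then heptane, 80 °C, dark
Reagents that add atoms: none
Why: Wittig reaction: inverse addition of the ylide to excess symmetrical dialdehyde limits olefination to one formyl group, and the hindered Z isomer at the new C11'=C12' bond is expected to isomerize to E on gentle heating, which is preferred over iodine catalysis because that could also isomerize the C9'=C10' bond next to the alkyne.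

Step 17
Reactants: 27 twenty-five-carbon polyenynal (as in step 16); 19 trihydroxy-ring phosphonium bromide (as in step 11)
Product: 28 (3S,5S,6S,3'R)-3'-O-(tert-butyldimethylsilyl)-3,5-bis-O-(triethylsilyl)-7',8'-didehydro-5,6-dihydro-β,β-carotene-3,5,6,3'-tetrol
Conditions: 19, NaN(SiMe3)2 (1.1 equiv), THF, −78 °C; then 27, −78 → 0 °C; then heptane/EtOAc, 70 °C, dark
Reagents that add atoms: none
Why: Wittig reaction of the allylic ylide with the polyenal forms the C11=C12 bond and completes the forty-carbon chain, tolerating the tertiary hydroxyl, and the hindered 11Z isomer is expected to equilibrate thermally to the all-E polyene.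

Step 18
Reactants: 28 tris-silylated tetrol (as in step 17)
Product: 29 (3S,5S,6S,3'R)-7',8'-didehydro-5,6-dihydro-β,β-carotene-3,5,6,3'-tetrol (CNP0160593.1)
Conditions: Bu4NF (6 equiv), AcOH (3 equiv), THF, 0 °C → rt, dark, argon
Reagents that add atoms: none
Why: Fluoride-mediated desilylation of the three silyl ethers under acetic acid buffering, with no acid strong enough to ionize the tertiary allylic C6 hydroxyl, should give the tetrol with all stereocentres unchanged.

**Compound list**

1 | (R)-lactic acid | C[C@@H](O)C(O)=O | starting material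
2 | pivalaldehyde | CC(C)(C)C=O | starting material
3 | (2R,5R)-2-tert-butyl-5-methyl-1,3-dioxolan-4-one | C[C@H]1O[C@@H](C(C)(C)C)OC1=O | intermediate
4 | allyl bromide | C=CCBr | starting material
5 | (2R,5S)-2-tert-butyl-5-methyl-5-(prop-2-en-1-yl)-1,3-dioxolan-4-one | C[C@@]1(CC=C)O[C@@H](C(C)(C)C)OC1=O | intermediate
6 | N,O-dimethylhydroxylamine hydrochloride | CNOC.Cl | starting material
7 | (2S)-2-hydroxy-N-methoxy-N,2-dimethylpent-4-enamide | C=CC[C@](C)(O)C(=O)N(C)OC | intermediate
8 | isopropenylmagnesium bromide | C=C(C)[Mg]Br | starting material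
9 | (4S)-4-hydroxy-2,4-dimethylhepta-1,6-dien-3-one | C=CC[C@](C)(O)C(=O)C(C)=C | intermediate
10 | (4S)-4,6,7-trihydroxy-2,4-dimethylhept-1-en-3-one (C6 epimers, not isolated) | OCC(O)C[C@](C)(O)C(=O)C(C)=C | intermediate
11 | (3S)-3-hydroxy-3,5-dimethyl-4-oxohex-5-enal | O=CC[C@](C)(O)C(=O)C(C)=C | intermediate
12 | (2S,4S)-2,4-dihydroxy-2,6-dimethylcyclohexan-1-one (C6 epimers) | O=C1C(C)C[C@H](O)C[C@]1(C)O | intermediate
13 | (2S,4S)-2,6-dimethyl-2,4-bis(triethylsilyloxy)cyclohexan-1-one (C6 epimers) | O=C1C(C)C[C@H](O[Si](CC)(CC)CC)C[C@]1(C)O[Si](CC)(CC)CC | intermediate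
14 | (4S,6S)-2,2,6-trimethyl-4,6-bis(triethylsilyloxy)cyclohexan-1-one | O=C1C(C)(C)C[C@H](O[Si](CC)(CC)CC)C[C@]1(C)O[Si](CC)(CC)CC | intermediate
15 | (2E)-3-methylpent-2-en-4-yn-1-ol | C#C/C(C)=C/CO | starting material
16 | (1R,2S,4S)-1-[(3E)-5-hydroxy-3-methylpent-3-en-1-yn-1-yl]-2,6,6-trimethyl-2,4-bis(triethylsilyloxy)cyclohexan-1-ol | OC/C=C(C)/C#C[C@]1(O)C(C)(C)C[C@H](O[Si](CC)(CC)CC)C[C@]1(C)O[Si](CC)(CC)CC | intermediate
17 | (1S,2S,4S)-1-[(1E,3E)-5-hydroxy-3-methylpenta-1,3-dien-1-yl]-2,6,6-trimethyl-2,4-bis(triethylsilyloxy)cyclohexan-1-ol | OC/C=C(C)/C=C/[C@]1(O)C(C)(C)C[C@H](O[Si](CC)(CC)CC)C[C@]1(C)O[Si](CC)(CC)CC | intermediate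
18 | (1S,2S,4S)-1-[(1E,3E)-5-bromo-3-methylpenta-1,3-dien-1-yl]-2,6,6-trimethyl-2,4-bis(triethylsilyloxy)cyclohexan-1-ol (not isolated) | BrC/C=C(C)/C=C/[C@]1(O)C(C)(C)C[C@H](O[Si](CC)(CC)CC)C[C@]1(C)O[Si](CC)(CC)CC | intermediate
19 | {(2E,4E)-5-[(1S,2S,4S)-1-hydroxy-2,6,6-trimethyl-2,4-bis(triethylsilyloxy)cyclohexyl]-3-methylpenta-2,4-dien-1-yl}triphenylphosphonium bromide | [Br-].c1ccccc1[P+](c1ccccc1)(c1ccccc1)C/C=C(C)/C=C/[C@]1(O)C(C)(C)C[C@H](O[Si](CC)(CC)CC)C[C@]1(C)O[Si](CC)(CC)CC | intermediate
20 | (4R,6R)-4-hydroxy-2,2,6-trimethylcyclohexan-1-one | CC1(C)C[C@H](O)C[C@@H](C)C1=O | starting material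
21 | (4R,6R)-4-(tert-butyldimethylsilyloxy)-2,2,6-trimethylcyclohexan-1-one | CC1(C)C[C@H](O[Si](C)(C)C(C)(C)C)C[C@@H](C)C1=O | intermediate
22 | (4R)-4-(tert-butyldimethylsilyloxy)-2,6,6-trimethylcyclohex-1-en-1-yl trifluoromethanesulfonate | CC1=C(OS(=O)(=O)C(F)(F)F)C(C)(C)C[C@H](O[Si](C)(C)C(C)(C)C)C1 | intermediate
23 | (2E)-5-[(4R)-4-(tert-butyldimethylsilyloxy)-2,6,6-trimethylcyclohex-1-en-1-yl]-3-methylpent-2-en-4-yn-1-ol | CC1=C(C#C/C(C)=C/CO)C(C)(C)C[C@H](O[Si](C)(C)C(C)(C)C)C1 | intermediate
24 | {[(1R)-4-[(3E)-5-bromo-3-methylpent-3-en-1-yn-1-yl]-3,5,5-trimethylcyclohex-3-en-1-yl]oxy}(tert-butyl)dimethylsilane (not isolated) | CC1=C(C#C/C(C)=C/CBr)C(C)(C)C[C@H](O[Si](C)(C)C(C)(C)C)C1 | intermediate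
25 | {(2E)-5-[(4R)-4-(tert-butyldimethylsilyloxy)-2,6,6-trimethylcyclohex-1-en-1-yl]-3-methylpent-2-en-4-yn-1-yl}triphenylphosphonium bromide | [Br-].CC1=C(C#C/C(C)=C/C[P+](c2ccccc2)(c2ccccc2)c2ccccc2)C(C)(C)C[C@H](O[Si](C)(C)C(C)(C)C)C1 | intermediate
26 | (2E,4E,6E)-2,7-dimethylocta-2,4,6-trienedial | O=C/C(C)=C/C=C/C=C(C)/C=O | starting material
27 | (2E,4E,6E,8E,10E)-13-[(4R)-4-(tert-butyldimethylsilyloxy)-2,6,6-trimethylcyclohex-1-en-1-yl]-2,7,11-trimethyltrideca-2,4,6,8,10-pentaen-12-ynal | CC1=C(C#C/C(C)=C/C=C/C(C)=C/C=C/C=C(C)/C=O)C(C)(C)C[C@H](O[Si](C)(C)C(C)(C)C)C1 | intermediate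
28 | (3S,5S,6S,3'R)-3'-O-(tert-butyldimethylsilyl)-3,5-bis-O-(triethylsilyl)-7',8'-didehydro-5,6-dihydro-β,β-carotene-3,5,6,3'-tetrol | CC1=C(C#C/C(C)=C/C=C/C(C)=C/C=C/C=C(C)/C=C/C=C(C)/C=C/[C@]2(O)C(C)(C)C[C@H](O[Si](CC)(CC)CC)C[C@]2(C)O[Si](CC)(CC)CC)C(C)(C)C[C@H](O[Si](C)(C)C(C)(C)C)C1 | intermediate
29 | (3S,5S,6S,3'R)-7',8'-didehydro-5,6-dihydro-β,β-carotene-3,5,6,3'-tetrol (CNP0160593.1) | CC1=C(C#C/C(C)=C/C=C/C(C)=C/C=C/C=C(C)/C=C/C=C(C)/C=C/[C@]2(O)C(C)(C)C[C@H](O)C[C@]2(C)O)C(C)(C)C[C@H](O)C1 | target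

**Step count.** Total: 18 steps. Longest linear sequence: 13 steps (steps 1–11, 17 and 18).

**Steps most likely to fail**

Step 6. The ring closure may be outrun by reduction of the enone, by reductive loss of the C5 oxygen or by dimerization, or it may proceed with poor facial control at C3. The fallback closes the same C2–C3 bond by ring-closing metathesis and sets C3 through a silicon tether. It sets out from 7 and returns at 14. Weinreb amide 7 is treated with prenylmagnesium chloride, which reacts at its tertiary terminus and gives the ketone (5S)-5-hydroxy-3,3,5-trimethylocta-1,7-dien-4-one F1 with the gem-dimethyl group already in place. The second-generation Grubbs catalyst closes the C2=C3 alkene to (6S)-6-hydroxy-2,2,6-trimethylcyclohex-3-en-1-one F2. Silylation of the tertiary hydroxyl with ClSiMe2H and Et3N gives the hydrosilyl ether (6S)-6-(dimethylsilyloxy)-2,2,6-trimethylcyclohex-3-en-1-one F3. Intramolecular hydrosilylation with H2PtCl6 delivers silicon to C3 on the face of the C5 oxygen and gives the bridged siloxane (1S,5S)-3,3,5,7,7-pentamethyl-6-oxa-7-silabicyclo[3.2.1]octan-4-one F4. Tamao oxidation (H2O2, KF, KHCO3) converts C3–Si into C3–OH with retention and gives the cis-diol (4S,6S)-4,6-dihydroxy-2,2,6-trimethylcyclohexan-1-one F5, which TESOTf and 2,6-lutidine convert into 14.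

Step 9. Addition of the dilithiated enynol to the doubly neopentyl ketone may be slow, attack from the methyl-bearing face may compete, or a silyl group may migrate to the new alkoxide. The fallback builds the chain in two smaller stages. It sets out from 14 and returns at 17, so that step 10 is no longer needed. Ethynylmagnesium bromide, the smallest alkynyl nucleophile, adds to 14 to give (1R,2S,4S)-1-ethynyl-2,6,6-trimethyl-2,4-bis(triethylsilyloxy)cyclohexan-1-ol F6. Hydrostannylation with Bu3SnH and PdCl2(PPh3)2 gives (1S,2S,4S)-1-[(E)-2-(tributylstannyl)ethenyl]-2,6,6-trimethyl-2,4-bis(triethylsilyloxy)cyclohexan-1-ol F7. Stille coupling of F7 with (E)-3-iodobut-2-en-1-ol (Pd2(dba)3, AsPh3, NMP) gives diene diol 17 directly.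

Step 11. Ionization of the dienyl bromide next to the tertiary carbinol may cause allylic transposition, elimination or loss of silyl groups before the phosphine captures it. The fallback exchanges the roles of the two coupling partners. It sets out from 17 and 27 and returns at 28, replacing steps 11 and 17. Diol 17 is oxidized with MnO2 to (2E,4E)-5-[(1S,2S,4S)-1-hydroxy-2,6,6-trimethyl-2,4-bis(triethylsilyloxy)cyclohexyl]-3-methylpenta-2,4-dienal F8. Aldehyde 27 is reduced with NaBH4 to (2E,4E,6E,8E,10E)-13-[(4R)-4-(tert-butyldimethylsilyloxy)-2,6,6-trimethylcyclohex-1-en-1-yl]-2,7,11-trimethyltrideca-2,4,6,8,10-pentaen-12-yn-1-ol F9. CBr4 and PPh3 convert F9 into the corresponding triphenylphosphonium bromide F10. Wittig reaction of F10 with F8 (NaN(SiMe3)2, THF, then gentle heating) forms the same C11=C12 bond and gives 28.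

**Further compounds**

F1 | step 6 | (5S)-5-hydroxy-3,3,5-trimethylocta-1,7-dien-4-one | C=CC[C@](C)(O)C(=O)C(C)(C)C=C
F2 | step 6 | (6S)-6-hydroxy-2,2,6-trimethylcyclohex-3-en-1-one | O=C1C(C)(C)C=CC[C@]1(C)O
F3 | step 6 | (6S)-6-(dimethylsilyloxy)-2,2,6-trimethylcyclohex-3-en-1-one | O=C1C(C)(C)C=CC[C@]1(C)O[SiH](C)C
F4 | step 6 | (1S,5S)-3,3,5,7,7-pentamethyl-6-oxa-7-silabicyclo[3.2.1]octan-4-one | O=C1C(C)(C)C[C@H]2C[C@]1(C)O[Si]2(C)C
F5 | step 6 | (4S,6S)-4,6-dihydroxy-2,2,6-trimethylcyclohexan-1-one | O=C1C(C)(C)C[C@H](O)C[C@]1(C)O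
F6 | step 9 | (1R,2S,4S)-1-ethynyl-2,6,6-trimethyl-2,4-bis(triethylsilyloxy)cyclohexan-1-ol | C#C[C@]1(O)C(C)(C)C[C@H](O[Si](CC)(CC)CC)C[C@]1(C)O[Si](CC)(CC)CC
F7 | step 9 | (1S,2S,4S)-1-[(E)-2-(tributylstannyl)ethenyl]-2,6,6-trimethyl-2,4-bis(triethylsilyloxy)cyclohexan-1-ol | CCCC[Sn](CCCC)(CCCC)/C=C/[C@]1(O)C(C)(C)C[C@H](O[Si](CC)(CC)CC)C[C@]1(C)O[Si](CC)(CC)CC
F8 | step 11 | (2E,4E)-5-[(1S,2S,4S)-1-hydroxy-2,6,6-trimethyl-2,4-bis(triethylsilyloxy)cyclohexyl]-3-methylpenta-2,4-dienal | O=C/C=C(C)/C=C/[C@]1(O)C(C)(C)C[C@H](O[Si](CC)(CC)CC)C[C@]1(C)O[Si](CC)(CC)CC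
F9 | step 11 | (2E,4E,6E,8E,10E)-13-[(4R)-4-(tert-butyldimethylsilyloxy)-2,6,6-trimethylcyclohex-1-en-1-yl]-2,7,11-trimethyltrideca-2,4,6,8,10-pentaen-12-yn-1-ol | CC1=C(C#C/C(C)=C/C=C/C(C)=C/C=C/C=C(C)/CO)C(C)(C)C[C@H](O[Si](C)(C)C(C)(C)C)C1
F10 | step 11 | {(2E,4E,6E,8E,10E)-13-[(4R)-4-(tert-butyldimethylsilyloxy)-2,6,6-trimethylcyclohex-1-en-1-yl]-2,7,11-trimethyltrideca-2,4,6,8,10-pentaen-12-yn-1-yl}triphenylphosphonium bromide | [Br-].CC1=C(C#C/C(C)=C/C=C/C(C)=C/C=C/C=C(C)/C[P+](c2ccccc2)(c2ccccc2)c2ccccc2)C(C)(C)C[C@H](O[Si](C)(C)C(C)(C)C)C1
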